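Ring numbering of the target used below: C1 (CH bearing CH2OAr), C2 (C–CH3), C3 (=CH), C4 (CH2), C5 (CH–OAc), C6 (CMe2). The last steps are acetylation of the C5 alcohol, CBS reduction of the C5 ketone, hydrolysis of a C5 ethyl enol ether and Mitsunobu etherification of the C1 hydroxymethyl group with umbelliferone.
The CH2O carbon and the C1 stereocentre are disconnected by a Wittig–Still [2,3] rearrangement to an (R)-carbinol at C3 of a cyclohexa-2,5-dienol (1,3-chirality transfer; the C2=C3 alkene is formed and the C3 oxygen leaves the ring). The carbinol comes from an achiral cross-conjugated dienone by CBS reduction, and the dienone from a silyl dienol ether by Saegusa–Ito oxidation.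
Key disconnection: the C2–C3 and C1–C6 bonds of the carbocycle, formed together when isopropenyllithium adds to 3-ethoxy-4,4-dimethylcyclobut-2-enone and the alkoxide undergoes 4π ring opening and 6π ring closure (ring expansion of the four-membered to the six-membered ring).
Enabling feature: the contiguous ring atoms C6 (quaternary, gem-dimethyl), C5 (oxygen-bearing), C4 and C3 are the four carbons of a 3-alkoxy-4,4-dimethylcyclobutenone, and C1, C2 and the C2 methyl are an isopropenyl group. The carbonyl oxygen at C3 is a temporary handle that the route removes.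
Order of ring formation: cyclobutenone by ketene–alkyne [2+2] (step 1), then the cyclohexadiene by ring expansion (step 2); the coumarin ring system is bought as umbelliferone.

Key step: step 2

Remark: the target is read as the trans (1R,5R) isomer, with CH2OAr and OAc on opposite faces of the ring; "future C…" in the steps refers to the ring numbering above.

Step 1
Reactants: 1 isobutyryl chloride (2-methylpropanoyl chloride); 2 ethoxyacetylene (ethoxyethyne)
Product: 4 3-ethoxy-4,4-dimethylcyclobut-2-en-1-one, via dimethylketene 3 (not isolated)
Conditions: Et3N, MeCN, slow addition of 1, rt to 40 °C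
Reagents that add atoms: none
Why: Dehydrochlorination of 1 should generate dimethylketene 3 in the presence of the electron-rich alkyne, and the ketene–alkyne [2+2] cycloaddition joins the alkyne CH carbon to the ketene carbonyl carbon, which gives the 3-alkoxycyclobutenone regioisomer 4.

Step 2
Reactants: 4 3-ethoxy-4,4-dimethylcyclobut-2-en-1-one; 5 2-bromopropene
Product: 10 [(5-ethoxy-2,4,4-trimethylcyclohexa-1,5-dien-1-yl)oxy]trimethylsilane, via isopropenyllithium 6 (not isolated), via lithium cyclobutenolate 7 (not isolated), via lithium trienolate 8 (not isolated), via lithium dienolate 9 (not isolated)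
Conditions: 5, t-BuLi (2 equiv), Et2O, −78 °C; then 4, THF, −78 °C to rt; then TMSCl, −78 °C to 0 °C
Reagents that add atoms: chlorotrimethylsilane, C[Si](C)(C)Cl
Why: Isopropenyllithium 6 adds 1,2 to the carbonyl of the vinylogous ester 4, which makes the future C2–C3 bond; on warming, the lithium cyclobutenolate 7 undergoes alkoxide-accelerated conrotatory 4π ring opening in which the oxido group rotates outward, so the isopropenyl group ends up cis to the ethoxy-bearing carbon in trienolate 8, and thermal disrotatory 6π electrocyclisation between the isopropenyl CH2 and the CMe2 terminus then makes the future C1–C6 bond and gives the cross-conjugated dienolate 9, which TMSCl silylates on oxygen. The closest known reaction type is the ring expansion of cyclobutenones to cyclohexenones by addition of alkenyllithium reagents, which runs through the same 4π opening and 6π closure of a 3-oxidohexatriene below room temperature. The one ring that is closed, the carbocycle, closes by 6π disrotatory electrocyclisation (a formal 6-endo closure onto the alkene terminus), while the four-membered ring is opened. No stereocentre is formed and 10 is achiral, so only the triene geometry has to be right, and the outward rotation of the oxido donor secures it. The step needs 1,2- rather than 1,4-addition and no enolisation, and 4 secures both: it has no acidic α-hydrogen (its C4 is quaternary, its C2 is vinylic) and the hard organolithium attacks the carbonyl at −78 °C. The gem-dimethyl terminus has no hydrogen to lose and becomes the quaternary C6 as it stands, with the oxygen-bearing C5 already next to it.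

Step 3
Reactants: 10 [(5-ethoxy-2,4,4-trimethylcyclohexa-1,5-dien-1-yl)oxy]trimethylsilane
Product: 11 3-ethoxy-4,4,6-trimethylcyclohexa-2,5-dien-1-one
Conditions: Pd(OAc)2 (1.05 equiv), MeCN, rt
Reagents that add atoms: none
Why: Saegusa–Ito oxidation: the silyl enol ether is converted into an enolate of divalent palladium, and β-hydride elimination toward the ring CH2 should give the endocyclic enone, an achiral cross-conjugated dienone whose carbonyl (future C3) has a methyl-bearing and an unsubstituted alkenyl flank.

Step 4
Reactants: 11 3-ethoxy-4,4,6-trimethylcyclohexa-2,5-dien-1-one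
Product: 12 (1R)-3-ethoxy-4,4,6-trimethylcyclohexa-2,5-dien-1-ol
Conditions: (S)-2-methyl-CBS-oxazaborolidine (20 mol%), catecholborane, toluene, −78 °C; then aq. NaHCO3; used crude
Reagents that add atoms: none
Why: Corey–Bakshi–Shibata reduction: with the (S)-catalyst the methyl-bearing alkenyl flank should act as the large group and the unsubstituted alkenyl flank as the small one, so 1,2-hydride delivery gives the (R)-carbinol, the stereocentre from which the C1 configuration is later derived.

Step 5
Reactants: 12 (1R)-3-ethoxy-4,4,6-trimethylcyclohexa-2,5-dien-1-ol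
Product: 14 tributyl({[(1R)-3-ethoxy-4,4,6-trimethylcyclohexa-2,5-dien-1-yl]oxy}methyl)stannane, via potassium alkoxide 13 (not isolated)
Conditions: KH, 18-crown-6 (cat.), THF, 0 °C; then Bu3SnCH2I, 0 °C to rt
Reagents that add atoms: tributyl(iodomethyl)stannane, CCCC[Sn](CCCC)(CCCC)CI
Why: Williamson etherification of the potassium alkoxide with the primary iodide runs under basic conditions, which the acid-labile doubly allylic carbinol tolerates, and does not touch the stereocentre.

Step 6
Reactants: 14 tributyl({[(1R)-3-ethoxy-4,4,6-trimethylcyclohexa-2,5-dien-1-yl]oxy}methyl)stannane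
Product: 16 [(1R)-5-ethoxy-2,6,6-trimethylcyclohexa-2,4-dien-1-yl]methanol, via lithiomethyl ether 15 (not isolated)
Conditions: n-BuLi, THF, −78 °C; then H2O
Reagents that add atoms: none
Why: Tin–lithium exchange gives the α-alkoxy organolithium 15, which should undergo the Wittig–Still [2,3]-sigmatropic rearrangement across the methyl-bearing alkene (the enol ether alkene is electron-rich and its terminus fully substituted), so the CH2O carbon is delivered suprafacially to the ring carbon next to CMe2 on the face that carried the C–O bond, which transfers the (R)-carbinol configuration to the new (R)-stereocentre (future C1) and forms the C2=C3 alkene.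

Step 7
Reactants: 16 [(1R)-5-ethoxy-2,6,6-trimethylcyclohexa-2,4-dien-1-yl]methanol; 17 umbelliferone (7-hydroxy-2H-chromen-2-one)
Product: 18 7-{[(1R)-5-ethoxy-2,6,6-trimethylcyclohexa-2,4-dien-1-yl]methoxy}-2H-chromen-2-one
Conditions: PPh3, DIAD, THF, 0 °C (betaine formed first); then 17 and 16, 0 °C to rt
Reagents that add atoms: none
Why: Mitsunobu etherification of the primary alcohol with the acidic phenol forms the aryl ether by SN2 at the CH2 carbon, so the adjacent stereocentre is untouched, and forming the betaine first keeps free azodicarboxylate away from the electron-rich diene.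

Step 8
Reactants: 18 7-{[(1R)-5-ethoxy-2,6,6-trimethylcyclohexa-2,4-dien-1-yl]methoxy}-2H-chromen-2-one
Product: 19 7-{[(1R)-2,6,6-trimethyl-5-oxocyclohex-2-en-1-yl]methoxy}-2H-chromen-2-one
Conditions: oxalic acid (0.2 equiv), THF–H2O, 0 °C
Reagents that add atoms: water, O
Why: Mild enol ether hydrolysis: kinetic protonation at the unsubstituted carbon next to the ethoxy-bearing carbon (future C4) should give the oxocarbenium ion that water converts into the C5 ketone, which leaves the C2=C3 alkene out of conjugation and the C1 stereocentre untouched.

Step 9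
Reactants: 19 7-{[(1R)-2,6,6-trimethyl-5-oxocyclohex-2-en-1-yl]methoxy}-2H-chromen-2-one
Product: 20 7-{[(1R,5R)-5-hydroxy-2,6,6-trimethylcyclohex-2-en-1-yl]methoxy}-2H-chromen-2-one
Conditions: (S)-2-methyl-CBS-oxazaborolidine (20 mol%), catecholborane, toluene, −78 to −40 °C; then aq. NaHCO3
Reagents that add atoms: none
Why: Corey–Bakshi–Shibata reduction with the same (S)-catalyst: the quaternary CMe2 flank is the large group and the CH2 flank the small one, so hydride should be delivered under reagent control to give the (5R)-alcohol, trans to the C1 side chain, while catecholborane at low temperature leaves the coumarin lactone and the alkene alone.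

Step 10
Reactants: 20 7-{[(1R,5R)-5-hydroxy-2,6,6-trimethylcyclohex-2-en-1-yl]methoxy}-2H-chromen-2-one
Product: 21 7-{[(1R,5R)-5-(acetyloxy)-2,6,6-trimethylcyclohex-2-en-1-yl]methoxy}-2H-chromen-2-one
Conditions: Ac2O, pyridine, DMAP (cat.), CH2Cl2, rt
Reagents that add atoms: acetic anhydride, CC(=O)OC(C)=O
Why: DMAP-catalysed acylation of the hindered secondary alcohol gives the acetate with retention of configuration and completes the target.

Compound list
1 | isobutyryl chloride | CC(C)C(=O)Cl | starting material
2 | ethoxyacetylene | CCOC#C | starting material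
3 | dimethylketene | CC(C)=C=O | intermediate
4 | 3-ethoxy-4,4-dimethylcyclobut-2-en-1-one | CCOC1=CC(=O)C1(C)C | intermediate
5 | 2-bromopropene | CC(Br)=C | starting material
6 | isopropenyllithium (prop-1-en-2-yllithium) | [Li]C(C)=C | intermediate
7 | lithium 3-ethoxy-4,4-dimethyl-1-(prop-1-en-2-yl)cyclobut-2-en-1-olate | CCOC1=CC([O-])(C(C)=C)C1(C)C.[Li+] | intermediate
8 | lithium (3E)-5-ethoxy-2,6-dimethylhepta-1,3,5-trien-3-olate | C=C(C)/C([O-])=C\C(OCC)=C(C)C.[Li+] | intermediate
9 | lithium 5-ethoxy-2,4,4-trimethylcyclohexa-1,5-dien-1-olate | CCOC1=CC([O-])=C(C)CC1(C)C.[Li+] | intermediate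
10 | [(5-ethoxy-2,4,4-trimethylcyclohexa-1,5-dien-1-yl)oxy]trimethylsilane | CCOC1=CC(O[Si](C)(C)C)=C(C)CC1(C)C | intermediate
11 | 3-ethoxy-4,4,6-trimethylcyclohexa-2,5-dien-1-one | CCOC1=CC(=O)C(C)=CC1(C)C | intermediate
12 | (1R)-3-ethoxy-4,4,6-trimethylcyclohexa-2,5-dien-1-ol | CCOC1=C[C@@H](O)C(C)=CC1(C)C | intermediate
13 | potassium (1R)-3-ethoxy-4,4,6-trimethylcyclohexa-2,5-dien-1-olate | CCOC1=C[C@@H]([O-])C(C)=CC1(C)C.[K+] | intermediate
14 | tributyl({[(1R)-3-ethoxy-4,4,6-trimethylcyclohexa-2,5-dien-1-yl]oxy}methyl)stannane | CCOC1=C[C@@H](OC[Sn](CCCC)(CCCC)CCCC)C(C)=CC1(C)C | intermediate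
15 | ({[(1R)-3-ethoxy-4,4,6-trimethylcyclohexa-2,5-dien-1-yl]oxy}methyl)lithium | CCOC1=C[C@@H](OC[Li])C(C)=CC1(C)C | intermediate
16 | [(1R)-5-ethoxy-2,6,6-trimethylcyclohexa-2,4-dien-1-yl]methanol | CCOC1=CC=C(C)[C@@H](CO)C1(C)C | intermediate
17 | umbelliferone (7-hydroxy-2H-chromen-2-one) | Oc1ccc2ccc(=O)oc2c1 | starting material
18 | 7-{[(1R)-5-ethoxy-2,6,6-trimethylcyclohexa-2,4-dien-1-yl]methoxy}-2H-chromen-2-one | CCOC1=CC=C(C)[C@@H](COc2ccc3ccc(=O)oc3c2)C1(C)C | intermediate
19 | 7-{[(1R)-2,6,6-trimethyl-5-oxocyclohex-2-en-1-yl]methoxy}-2H-chromen-2-one | O=C1CC=C(C)[C@@H](COc2ccc3ccc(=O)oc3c2)C1(C)C | intermediate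
20 | 7-{[(1R,5R)-5-hydroxy-2,6,6-trimethylcyclohex-2-en-1-yl]methoxy}-2H-chromen-2-one | O[C@@H]1CC=C(C)[C@@H](COc2ccc3ccc(=O)oc3c2)C1(C)C | intermediate
21 | 7-{[(1R,5R)-5-(acetyloxy)-2,6,6-trimethylcyclohex-2-en-1-yl]methoxy}-2H-chromen-2-one | CC(=O)O[C@@H]1CC=C(C)[C@@H](COc2ccc3ccc(=O)oc3c2)C1(C)C | target

Total step count: 10. Longest linear sequence: 10 steps (from 1 and 2 to 21); 5 and 17 are bought and enter at steps 2 and 7.

Steps most likely to fail

Step 2. The organolithium may add in conjugate fashion or open the strained ring instead of adding to the carbonyl. After ring opening, the 6π closure onto the fully substituted terminus may be slow enough for the trienolate to isomerise by proton transfer or to oligomerise. The fallback sets out from 4 and 5 and returns at 10. It separates the addition from the pericyclic events and runs the latter on a neutral substrate. Isopropenyllithium from 5 is added to 4 at −78 °C and the cold alkoxide is silylated at once with TMSCl to give [(3-ethoxy-4,4-dimethyl-1-(prop-1-en-2-yl)cyclobut-2-en-1-yl)oxy]trimethylsilane F1. Thermolysis of F1 in toluene (80 to 110 °C, base-washed glassware) should bring about thermal conrotatory ring opening with the silyloxy group rotating outward and disrotatory 6π closure of the neutral silyloxytriene, which gives 10 directly.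

Step 4. The catalyst may discriminate poorly between the two alkenyl flanks of the cross-conjugated ketone, and the doubly allylic, enol-ether-activated carbinol may ionise during work-up, with loss of configuration or aromatisation by methyl shift. The fallback sets out from 11 and returns at 12. Luche reduction (NaBH4, CeCl3·7H2O, MeOH, −78 °C) gives racemic 3-ethoxy-4,4,6-trimethylcyclohexa-2,5-dien-1-ol F2. Lipase-catalysed acylation (immobilised Candida antarctica lipase B, vinyl acetate, MTBE, rt) should acylate the (R)-enantiomer preferentially to give (1R)-3-ethoxy-4,4,6-trimethylcyclohexa-2,5-dien-1-yl acetate F3. After separation, methanolysis of F3 (K2CO3, MeOH, 0 °C) returns 12, and the unreacted (S)-alcohol can be re-oxidised to 11 with MnO2 and recycled.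

Step 8. The dienol ether may be protonated at the methyl-bearing terminus, or the alkene may migrate into conjugation with the new ketone under acid catalysis. The fallback sets out from 18 and returns at 19. Hydrolysis under equilibrating conditions (aq. HCl, THF, rt) is allowed to go fully to the conjugated enone 7-{[(1R)-2,6,6-trimethyl-5-oxocyclohex-3-en-1-yl]methoxy}-2H-chromen-2-one F4 (mixture of epimers at the methyl-bearing carbon). Soft enolisation (TMSOTf, Et3N, CH2Cl2, 0 °C), which can only remove the γ-hydrogen because the α'-carbon is quaternary, gives the extended silyl dienol ether 7-({(1R)-2,6,6-trimethyl-5-[(trimethylsilyl)oxy]cyclohexa-2,4-dien-1-yl}methoxy)-2H-chromen-2-one F5. Desilylation with kinetic α-protonation of the dienolate (TBAF, AcOH, THF, −78 °C) should return the deconjugated ketone 19.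

Further compounds
F1 | step 2 | [(3-ethoxy-4,4-dimethyl-1-(prop-1-en-2-yl)cyclobut-2-en-1-yl)oxy]trimethylsilane (racemic) | CCOC1=CC(O[Si](C)(C)C)(C(C)=C)C1(C)C
F2 | step 4 | rac-3-ethoxy-4,4,6-trimethylcyclohexa-2,5-dien-1-ol | CCOC1=CC(O)C(C)=CC1(C)C
F3 | step 4 | (1R)-3-ethoxy-4,4,6-trimethylcyclohexa-2,5-dien-1-yl acetate | CCOC1=C[C@@H](OC(C)=O)C(C)=CC1(C)C
F4 | step 8 | 7-{[(1R)-2,6,6-trimethyl-5-oxocyclohex-3-en-1-yl]methoxy}-2H-chromen-2-one (epimers at the methyl-bearing carbon) | O=C1C=CC(C)[C@@H](COc2ccc3ccc(=O)oc3c2)C1(C)C
F5 | step 8 | 7-({(1R)-2,6,6-trimethyl-5-[(trimethylsilyl)oxy]cyclohexa-2,4-dien-1-yl}methoxy)-2H-chromen-2-one | C[Si](C)(C)OC1=CC=C(C)[C@@H](COc2ccc3ccc(=O)oc3c2)C1(C)C
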